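**Assumption:** the target SMILES has no stereocentre, so vismiaphenone E is achiral and no enantiocontrol is needed; the stereocentres in 7, 10 and 16 are racemic and are erased later in the route.

## Retrosynthetic overview

- Target ⇐ removal of three MOM ethers from the protected benzophenone; the ketone ⇐ oxidation of a diaryl carbinol.
- Diaryl carbinol ⇐ C6-lithiated 5,7-bis(MOM)-8-prenyl-2,2-dimethylchromene + 4-(MOM-oxy)benzaldehyde; C6–H is the only aromatic hydrogen, so the acyl position is fixed.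
- Chromene ⇐ intermolecular aldol-type condensation of 2-prenyl-3,5-bis(MOM-oxy)phenol with prenal (forms C4–C4a), then dehydration and oxa-6π closure; one free OH and one free ortho carbon fix the regiochemistry.
- 2-Prenylphenol ⇐ aromatic Claisen rearrangement of the 1,1-dimethylallyl ether ⇐ 3,5-bis(MOM-oxy)phenol ⇐ phloroglucinol.
- Ring order: both benzene rings are bought; the pyran ring is the only ring formed (step 5).

## Route

**Step 1**
Reactants: 1 phloroglucinol; 2 chloromethyl methyl ether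
Product: 3 3,5-bis(methoxymethoxy)phenol
Conditions: MOMCl (2.0 equiv), i-Pr2NEt (2.2 equiv), DMF, 0 °C → rt; chromatography
Reagents that add atoms: chloromethyl methyl ether (2), COCCl
Why: Statistical O-alkylation (MOM protection) of three equivalent phenols gives the bis-ether as the main, separable component (about 35–45% expected) and leaves exactly one free OH.

**Step 2**
Reactants: 3 3,5-bis(methoxymethoxy)phenol; 4 3-chloro-3-methylbut-1-yne
Product: 5 1,3-bis(methoxymethoxy)-5-[(2-methylbut-3-yn-2-yl)oxy]benzene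
Conditions: 4 (1.3 equiv), DBU (1.5 equiv), CuCl2·2H2O (1 mol %), MeCN, 0 °C → rt
Reagents that add atoms: 3-chloro-3-methylbut-1-yne (4), CC(C)(Cl)C#C
Why: Copper-catalysed propargylic etherification of the phenol gives the tertiary aryl propargyl ether cleanly under mild base, without C-alkylation.

**Step 3**
Reactants: 5 1,3-bis(methoxymethoxy)-5-[(2-methylbut-3-yn-2-yl)oxy]benzene
Product: 6 1,3-bis(methoxymethoxy)-5-[(2-methylbut-3-en-2-yl)oxy]benzene
Conditions: H2 (1 atm), Lindlar catalyst (Pd/CaCO3–Pb), quinoline, EtOAc, rt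
Reagents that add atoms: none
Why: Lindlar semihydrogenation stops at the terminal alkene, and nothing else in 5 is reducible.

**Step 4**
Reactants: 6 1,3-bis(methoxymethoxy)-5-[(2-methylbut-3-en-2-yl)oxy]benzene
Product: 8 3,5-bis(methoxymethoxy)-2-(3-methylbut-2-en-1-yl)phenol, via ortho-dienone 7 (not isolated)
Conditions: xylene, 130 °C
Reagents that add atoms: none
Why: Aromatic Claisen [3,3] rearrangement of the reverse-prenyl ether delivers a normal prenyl group to an ortho carbon (both ortho positions are equivalent), and the dienone tautomerises to the phenol.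

**Step 5**
Reactants: 8 3,5-bis(methoxymethoxy)-2-(3-methylbut-2-en-1-yl)phenol; 9 3-methylbut-2-enal (prenal)
Product: 12 5,7-bis(methoxymethoxy)-2,2-dimethyl-8-(3-methylbut-2-en-1-yl)-2H-chromene, via aldol adduct 10 (not isolated), via ortho-quinone methide 11 (not isolated)
Conditions: 9 (2 equiv), ethylenediammonium diacetate (EDDA, 20 mol %), xylene, 140 °C, sealed tube
Reagents that add atoms: 3-methylbut-2-enal (9), CC(C)=CC=O
Why: EDDA-catalysed intermolecular aldol-type (Knoevenagel) condensation of the only free ortho carbon with the aldehyde, dehydration to the ortho-quinone methide and oxa-6π electrocyclisation onto the only free OH give the 2,2-dimethylchromene as a single regioisomer; no stereocentre remains.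

**Step 6**
Reactants: 13 4-hydroxybenzaldehyde; 2 chloromethyl methyl ether
Product: 14 4-(methoxymethoxy)benzaldehyde
Conditions: MOMCl (1.2 equiv), i-Pr2NEt (1.5 equiv), CH2Cl2, 0 °C → rt
Reagents that add atoms: chloromethyl methyl ether (2), COCCl
Why: Standard MOM protection of a phenol, which removes the acidic OH before the organolithium step.

**Step 7**
Reactants: 12 5,7-bis(methoxymethoxy)-2,2-dimethyl-8-(3-methylbut-2-en-1-yl)-2H-chromene; 14 4-(methoxymethoxy)benzaldehyde
Product: 16 (±)-[5,7-bis(methoxymethoxy)-2,2-dimethyl-8-(3-methylbut-2-en-1-yl)-2H-chromen-6-yl][4-(methoxymethoxy)phenyl]methanol, via aryllithium 15 (not isolated)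
Conditions: n-BuLi (1.15 equiv), THF, 0 °C, 1 h; then 14 (1.3 equiv), −78 → 0 °C; then H2O
Reagents that add atoms: 4-(methoxymethoxy)benzaldehyde (14), COCOc1ccc(C=O)cc1
Why: Directed ortho-metalation at C6–H, the only aromatic hydrogen and flanked by two OMOM groups, followed by 1,2-addition of the aryllithium to the aldehyde; the new carbinol centre is racemic and is removed in step 8.

**Step 8**
Reactants: 16 (±)-[5,7-bis(methoxymethoxy)-2,2-dimethyl-8-(3-methylbut-2-en-1-yl)-2H-chromen-6-yl][4-(methoxymethoxy)phenyl]methanol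
Product: 17 [5,7-bis(methoxymethoxy)-2,2-dimethyl-8-(3-methylbut-2-en-1-yl)-2H-chromen-6-yl][4-(methoxymethoxy)phenyl]methanone
Conditions: IBX (1.5 equiv), DMSO, rt
Reagents that add atoms: none
Why: IBX oxidation of the doubly benzylic alcohol is fast and essentially neutral, so the acid-sensitive benzhydrol, the MOM acetals and both alkenes survive.

**Step 9**
Reactants: 17 [5,7-bis(methoxymethoxy)-2,2-dimethyl-8-(3-methylbut-2-en-1-yl)-2H-chromen-6-yl][4-(methoxymethoxy)phenyl]methanone
Product: 18 vismiaphenone E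
Conditions: HCl (ca. 1 M) in MeOH, rt → 40 °C, monitored and stopped at full conversion
Reagents that add atoms: none
Why: Acid-catalysed transacetalisation removes all three MOM ethers (the two carbonyl-chelated ones fastest) under conditions mild enough to leave the prenyl group and the chromene intact.

## Compound list

1 | phloroglucinol (benzene-1,3,5-triol) | Oc1cc(O)cc(O)c1 | starting material
2 | chloromethyl methyl ether (MOMCl) | COCCl | starting material
3 | 3,5-bis(methoxymethoxy)phenol | COCOc1cc(O)cc(OCOC)c1 | intermediate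
4 | 3-chloro-3-methylbut-1-yne | CC(C)(Cl)C#C | starting material
5 | 1,3-bis(methoxymethoxy)-5-[(2-methylbut-3-yn-2-yl)oxy]benzene | COCOc1cc(OCOC)cc(OC(C)(C)C#C)c1 | intermediate
6 | 1,3-bis(methoxymethoxy)-5-[(2-methylbut-3-en-2-yl)oxy]benzene | COCOc1cc(OCOC)cc(OC(C)(C)C=C)c1 | intermediate
7 | 3,5-bis(methoxymethoxy)-6-(3-methylbut-2-en-1-yl)cyclohexa-2,4-dien-1-one (racemic ortho-dienone; not isolated) | O=C1C=C(OCOC)C=C(OCOC)C1CC=C(C)C | intermediate
8 | 3,5-bis(methoxymethoxy)-2-(3-methylbut-2-en-1-yl)phenol | CC(C)=CCc1c(O)cc(OCOC)cc1OCOC | intermediate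
9 | 3-methylbut-2-enal (prenal) | CC(C)=CC=O | starting material
10 | 2-(1-hydroxy-3-methylbut-2-en-1-yl)-3,5-bis(methoxymethoxy)-6-(3-methylbut-2-en-1-yl)phenol (racemic aldol adduct; not isolated) | CC(C)=CCc1c(O)c(C(O)C=C(C)C)c(OCOC)cc1OCOC | intermediate
11 | (6Z)-3,5-bis(methoxymethoxy)-2-(3-methylbut-2-en-1-yl)-6-(3-methylbut-2-en-1-ylidene)cyclohexa-2,4-dien-1-one (ortho-quinone methide; not isolated) | CC(C)=C/C=C1\C(=O)C(CC=C(C)C)=C(OCOC)C=C1OCOC | intermediate
12 | 5,7-bis(methoxymethoxy)-2,2-dimethyl-8-(3-methylbut-2-en-1-yl)-2H-chromene | CC(C)=CCc1c(OCOC)cc(OCOC)c2c1OC(C)(C)C=C2 | intermediate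
13 | 4-hydroxybenzaldehyde | O=Cc1ccc(O)cc1 | starting material
14 | 4-(methoxymethoxy)benzaldehyde | COCOc1ccc(C=O)cc1 | intermediate
15 | [5,7-bis(methoxymethoxy)-2,2-dimethyl-8-(3-methylbut-2-en-1-yl)-2H-chromen-6-yl]lithium (not isolated) | CC(C)=CCc1c(OCOC)c([Li])c(OCOC)c2c1OC(C)(C)C=C2 | intermediate
16 | (±)-[5,7-bis(methoxymethoxy)-2,2-dimethyl-8-(3-methylbut-2-en-1-yl)-2H-chromen-6-yl][4-(methoxymethoxy)phenyl]methanol | CC(C)=CCc1c(OCOC)c(C(O)c2ccc(OCOC)cc2)c(OCOC)c2c1OC(C)(C)C=C2 | intermediate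
17 | [5,7-bis(methoxymethoxy)-2,2-dimethyl-8-(3-methylbut-2-en-1-yl)-2H-chromen-6-yl][4-(methoxymethoxy)phenyl]methanone | CC(C)=CCc1c(OCOC)c(C(=O)c2ccc(OCOC)cc2)c(OCOC)c2c1OC(C)(C)C=C2 | intermediate
18 | vismiaphenone E, [5,7-dihydroxy-2,2-dimethyl-8-(3-methylbut-2-en-1-yl)-2H-chromen-6-yl](4-hydroxyphenyl)methanone (achiral) | CC(C)=CCc1c(O)c(C(=O)c2ccc(O)cc2)c(O)c2c1OC(C)(C)C=C2 | target

## Summary

Total step count: 9.
Longest linear sequence: 8 steps (steps 1, 2, 3, 4, 5, 7, 8, 9 from phloroglucinol); step 6 is a one-step side branch.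

## Three steps most likely to fail

**Step 5 (chromene annulation).** The mono-phenol 8 is hindered and less nucleophilic than a resorcinol, and prenal can oligomerise before it condenses. The fallback sets out from 8 and replaces the aldol-type condensation with a sigmatropic route. Copper-catalysed O-alkylation of 8 with 4 (DBU, cat. CuCl2, MeCN, 0 °C) gives the aryl 1,1-dimethylpropargyl ether F1. Heating F1 in PhNEt2 at 150–180 °C brings about propargyl Claisen rearrangement, 1,5-hydrogen shift and oxa-6π closure onto the same ortho carbon, and the route is rejoined at 12.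

**Step 7 (lithiation of the chromene and addition to 14).** n-BuLi may attack the chromene double bond or deprotonate the benzylic-allylic CH2 of the prenyl group instead of C6–H. The fallback sets out from 8 and installs the aroyl group before the pyran ring exists. Silylation (TIPSCl, imidazole, DMF) gives the triisopropylsilyl ether F2. n-BuLi (THF, 0 °C) metalates the position between the two OMOM groups to give the aryllithium F3, which adds to 14 to give the diaryl carbinol F4. IBX (DMSO, rt) gives the silyl-protected benzophenone F5, and TBAF/AcOH (THF, 0 °C) frees the para-phenol to give the hydroxybenzophenone F6. EDDA-catalysed condensation of F6 with 9 then closes the pyran ring on its only free OH, and the route is rejoined at 17.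

**Step 9 (global MOM removal).** Forcing the less labile 4'-OMOM group with protic acid risks cyclisation of the 7-OH onto the 8-prenyl group (dihydropyran formation) or addition to the alkenes. The fallback sets out from 12 and uses an orthogonal protecting-group set so that no protic acid meets the free prenylphenol. The aryllithium 15 is added to purchased 4-(tert-butyldimethylsilyloxy)benzaldehyde (CC(C)(C)[Si](C)(C)Oc1ccc(C=O)cc1) to give the silyl-protected carbinol F7, and IBX gives the silyl-protected ketone F8. ZnBr2/n-PrSH (CH2Cl2, 0 °C, a few minutes) removes the two carbonyl-chelated MOM ethers to give the dihydroxy ketone F9. TBAF/AcOH (THF, 0 °C) then cleaves the aryl silyl ether, and the route is rejoined at 18.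

## Further compounds

F1 | step 5 | 1,5-bis(methoxymethoxy)-2-(3-methylbut-2-en-1-yl)-3-[(2-methylbut-3-yn-2-yl)oxy]benzene | CC(C)=CCc1c(OC(C)(C)C#C)cc(OCOC)cc1OCOC
F2 | step 7 | [3,5-bis(methoxymethoxy)-2-(3-methylbut-2-en-1-yl)phenoxy]tri(propan-2-yl)silane | CC(C)=CCc1c(O[Si](C(C)C)(C(C)C)C(C)C)cc(OCOC)cc1OCOC
F3 | step 7 | [2,6-bis(methoxymethoxy)-3-(3-methylbut-2-en-1-yl)-4-(triisopropylsilyloxy)phenyl]lithium | CC(C)=CCc1c(O[Si](C(C)C)(C(C)C)C(C)C)cc(OCOC)c([Li])c1OCOC
F4 | step 7 | (±)-[2,6-bis(methoxymethoxy)-3-(3-methylbut-2-en-1-yl)-4-(triisopropylsilyloxy)phenyl][4-(methoxymethoxy)phenyl]methanol | CC(C)=CCc1c(O[Si](C(C)C)(C(C)C)C(C)C)cc(OCOC)c(C(O)c2ccc(OCOC)cc2)c1OCOC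
F5 | step 7 | [2,6-bis(methoxymethoxy)-3-(3-methylbut-2-en-1-yl)-4-(triisopropylsilyloxy)phenyl][4-(methoxymethoxy)phenyl]methanone | CC(C)=CCc1c(O[Si](C(C)C)(C(C)C)C(C)C)cc(OCOC)c(C(=O)c2ccc(OCOC)cc2)c1OCOC
F6 | step 7 | [4-hydroxy-2,6-bis(methoxymethoxy)-3-(3-methylbut-2-en-1-yl)phenyl][4-(methoxymethoxy)phenyl]methanone | CC(C)=CCc1c(O)cc(OCOC)c(C(=O)c2ccc(OCOC)cc2)c1OCOC
F7 | step 9 | (±)-[5,7-bis(methoxymethoxy)-2,2-dimethyl-8-(3-methylbut-2-en-1-yl)-2H-chromen-6-yl][4-(tert-butyldimethylsilyloxy)phenyl]methanol | CC(C)=CCc1c(OCOC)c(C(O)c2ccc(O[Si](C)(C)C(C)(C)C)cc2)c(OCOC)c2c1OC(C)(C)C=C2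
F8 | step 9 | [5,7-bis(methoxymethoxy)-2,2-dimethyl-8-(3-methylbut-2-en-1-yl)-2H-chromen-6-yl][4-(tert-butyldimethylsilyloxy)phenyl]methanone | CC(C)=CCc1c(OCOC)c(C(=O)c2ccc(O[Si](C)(C)C(C)(C)C)cc2)c(OCOC)c2c1OC(C)(C)C=C2
F9 | step 9 | [5,7-dihydroxy-2,2-dimethyl-8-(3-methylbut-2-en-1-yl)-2H-chromen-6-yl][4-(tert-butyldimethylsilyloxy)phenyl]methanone | CC(C)=CCc1c(O)c(C(=O)c2ccc(O[Si](C)(C)C(C)(C)C)cc2)c(O)c2c1OC(C)(C)C=C2
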